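## Retrosynthetic overview
1. The target is a flavonol–flavone biaryl (C6 of the flavonol to C3′ of the flavone B ring). It is disconnected by Suzuki coupling into a 6‑iodo‑3,7‑bis(MOM) flavonol and a flavone‑3′‑Bpin. Final global MOM removal gives the target.
2. The flavone‑3′‑Bpin comes from 5‑hydroxy‑4′,7‑dimethoxyflavone by a proposed new Ir‑catalysed C–H borylation at C3′ (ortho to OMe). That flavone comes from a chalcone (Claisen–Schmidt) by I2/DMSO cyclisation.
3. The iodo‑flavonol comes from resacetophenone: C5 iodination, 4‑OH MOM protection, Claisen–Schmidt, then Algar–Flynn–Oyamada (AFO) ring closure with 3‑hydroxylation, then 3‑OH MOM protection.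
4. Ring order: flavone pyranone (I2/DMSO), then its C–B bond; flavonol pyranone (AFO); then the biaryl bond; then deprotection.

Assumptions (one line each):
- The target has no stereocentres, and the C6–C3′ biaryl axis has only two ortho substituents and is not configurationally stable, so "single enantiomer" is trivially satisfied. The only stereo‑descriptor in the route is the E‑chalcone geometry, which is thermodynamic and irrelevant to the product.
- Iodination of 2′,4′‑dihydroxyacetophenone with NIS occurs mainly at C5′ (para to 2′‑OH, ortho to 4′‑OH); minor C3′ isomer is removed by chromatography.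

## Route

**Step 1**
Reactants: 1 (2′,6′‑dihydroxy‑4′‑methoxyacetophenone); 2 (4‑methoxybenzaldehyde)
Product: 3 ((E)‑2′,6′‑dihydroxy‑4,4′‑dimethoxychalcone)
Conditions: 50% aq. KOH, EtOH, rt, 24 h; then aq. HCl
Reagents that add atoms: none
Why: Claisen–Schmidt condensation; the ketone enolate adds to the aldehyde and dehydrates to the conjugated E‑enone. No stereocentre is formed.

**Step 2**
Reactants: 3
Product: 4 (5‑hydroxy‑4′,7‑dimethoxyflavone)
Conditions: I2 (0.2 equiv), DMSO, 130 °C, 3 h
Reagents that add atoms: none (I2/DMSO acts as the oxidant)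
Why: Oxidative cyclisation of a 2′‑hydroxychalcone (I2/DMSO) by oxa‑Michael addition to the flavanone followed by iodine‑mediated dehydrogenation. Compound 1 is symmetric about its C1–C4 axis, so either ortho OH gives the same 5‑OH‑7‑OMe pattern. No stereocentre.

**Step 3 (key new step)**
Reactants: 4; 5 (bis(pinacolato)diboron)
Product: 6 (5‑hydroxy‑4′,7‑dimethoxy‑3′‑(Bpin)flavone)
Conditions: [Ir(cod)OMe]2 (1.5 mol%), dtbpy (3 mol%), B2pin2 (0.6 equiv), THF, 80 °C, sealed tube, 16 h; recover and recycle 4
Reagents that add atoms: B2pin2, 5, CC1(C)OB(OC1(C)C)B1OC(C)(C)C(C)(C)O1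
Why: Proposed new method: site‑selective, sterically controlled Ir‑catalysed C–H borylation of a polyoxygenated, free‑5‑OH flavone at B‑ring C3′.
- Mechanism: Ir(dtbpy)(Bpin)3 activates the most accessible and most acidic aryl C–H by oxidative addition and reductive elimination.
- Selectivity: C3′/C5′ (ortho to small OMe, meta to chromonyl) beats C2′/C6′ (ortho to the bulky chromon‑2‑yl). A‑ring C6–H and C8–H are each flanked by two substituents. The 5‑OH is locked in a chelate with C4=O, so it neither O‑borylates nor poisons Ir.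
- Over‑borylation: limiting B2pin2 and recycling of 4 control mono‑ versus di‑borylation at C3′/C5′.
- Closest known reaction: Ishiyama–Miyaura–Hartwig borylation of 1,4‑disubstituted arenes, not yet shown on a flavone B ring.
- No stereocentre.

**Step 4**
Reactants: 7 (2′,4′‑dihydroxyacetophenone); 8 (N‑iodosuccinimide)
Product: 9 (2′,4′‑dihydroxy‑5′‑iodoacetophenone)
Conditions: NIS (1.05 equiv), MeCN, 0 °C to rt, 2 h
Reagents that add atoms: NIS, O=C1CCC(=O)N1I
Why: Electrophilic aromatic iodination of the activated resorcinol ring; C5′ is para to 2′‑OH and ortho to 4′‑OH and is the least hindered activated site.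

**Step 5**
Reactants: 9; 10 (chloromethyl methyl ether)
Product: 11 (2′‑hydroxy‑5′‑iodo‑4′‑(methoxymethoxy)acetophenone)
Conditions: MOMCl (1.05 equiv), DIPEA, CH2Cl2, 0 °C to rt, 4 h
Reagents that add atoms: MOMCl, ClCOC
Why: The 4′‑OH is the more acidic phenol, while the 2′‑OH is H‑bonded to the C=O, so protection is regioselective (Williamson‑type O‑alkylation).

**Step 6**
Reactants: 11; 2
Product: 12 ((E)‑2′‑hydroxy‑5′‑iodo‑4′‑(methoxymethoxy)‑4‑methoxychalcone)
Conditions: KOH, EtOH/H2O, rt, 16 h
Reagents that add atoms: none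
Why: Claisen–Schmidt condensation; MOM ether and aryl iodide are base‑stable. No stereocentre.

**Step 7**
Reactants: 12; 13 (hydrogen peroxide)
Product: 14 (3‑hydroxy‑6‑iodo‑7‑(methoxymethoxy)‑4′‑methoxyflavone)
Conditions: 30% H2O2, 2 M NaOH, MeOH, 0 °C to rt, 12 h
Reagents that add atoms: H2O2, OO
Why: Algar–Flynn–Oyamada reaction; nucleophilic epoxidation of the enone, then phenoxide opening and cyclisation, then tautomerisation to the flavonol. The product is planar and aromatic, so no stereocentre remains.

**Step 8**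
Reactants: 14; 10
Product: 15 (6‑iodo‑3,7‑bis(methoxymethoxy)‑4′‑methoxyflavone)
Conditions: NaH (1.2 equiv), DMF, 0 °C, then MOMCl (1.2 equiv), 1 h
Reagents that add atoms: MOMCl, ClCOC
Why: Deprotonation of the acidic 3‑OH followed by O‑alkylation; this avoids free flavonol chelation of Pd in the next step.

**Step 9**
Reactants: 15; 6
Product: 16 (protected biflavonoid: 6‑(flavon‑3′‑yl) flavonol bis‑MOM ether)
Conditions: Pd(OAc)2 (5 mol%), SPhos (10 mol%), K3PO4, dioxane/H2O 4:1, 90 °C, 12 h
Reagents that add atoms: none (both coupling partners are the reactants)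
Why: Suzuki–Miyaura coupling; the SPhos/Pd system handles the di‑ortho‑substituted biaryl, and the chelated 5‑OH, enones and MOM ethers are tolerated. No stereocentre (the biaryl axis is not configurationally stable).

**Step 10**
Reactants: 16
Product: 17 (target)
Conditions: 3 M HCl, THF/MeOH 1:1, 60 °C, 6 h
Reagents that add atoms: none (the product hydroxyls retain the original oxygens)
Why: Acid‑mediated acetal hydrolysis removes both MOM groups (3‑O and 7‑O). The aryl methyl ethers, the 5‑OH and the flavone/flavonol cores are stable. The target has no stereocentres.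

## Compound list
1 | 2′,6′‑dihydroxy‑4′‑methoxyacetophenone | COc1cc(O)c(C(C)=O)c(O)c1 | starting material
2 | 4‑methoxybenzaldehyde | COc1ccc(C=O)cc1 | starting material
3 | (E)‑2′,6′‑dihydroxy‑4,4′‑dimethoxychalcone | COc1ccc(/C=C/C(=O)c2c(O)cc(OC)cc2O)cc1 | intermediate
4 | 5‑hydroxy‑4′,7‑dimethoxyflavone | COc1ccc(cc1)-c1cc(=O)c2c(O)cc(OC)cc2o1 | intermediate
5 | bis(pinacolato)diboron | CC1(C)OB(OC1(C)C)B1OC(C)(C)C(C)(C)O1 | reagent
6 | 5‑hydroxy‑4′,7‑dimethoxy‑3′‑(Bpin)flavone | COc1ccc(cc1B1OC(C)(C)C(C)(C)O1)-c1cc(=O)c2c(O)cc(OC)cc2o1 | intermediate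
7 | 2′,4′‑dihydroxyacetophenone | CC(=O)c1ccc(O)cc1O | starting material
8 | N‑iodosuccinimide | O=C1CCC(=O)N1I | reagent
9 | 2′,4′‑dihydroxy‑5′‑iodoacetophenone | CC(=O)c1cc(I)c(O)cc1O | intermediate
10 | chloromethyl methyl ether | ClCOC | reagent
11 | 2′‑hydroxy‑5′‑iodo‑4′‑(MOMO)acetophenone | CC(=O)c1cc(I)c(OCOC)cc1O | intermediate
12 | (E)‑2′‑hydroxy‑5′‑iodo‑4′‑(MOMO)‑4‑methoxychalcone | COc1ccc(/C=C/C(=O)c2cc(I)c(OCOC)cc2O)cc1 | intermediate
13 | hydrogen peroxide | OO | reagent
14 | 3‑hydroxy‑6‑iodo‑7‑(MOMO)‑4′‑methoxyflavone | COc1ccc(cc1)-c1oc2cc(OCOC)c(I)cc2c(=O)c1O | intermediate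
15 | 6‑iodo‑3,7‑bis(MOMO)‑4′‑methoxyflavone | COc1ccc(cc1)-c1oc2cc(OCOC)c(I)cc2c(=O)c1OCOC | intermediate
16 | protected biflavonoid | COc1ccc(cc1)-c1oc2cc(OCOC)c(cc2c(=O)c1OCOC)-c1cc(ccc1OC)-c1cc(=O)c2c(O)cc(OC)cc2o1 | intermediate
17 | target (achiral, no stereocentres) | COc1ccc(cc1)-c1oc2cc(O)c(cc2c(=O)c1O)-c1cc(ccc1OC)-c1cc(=O)c2c(O)cc(OC)cc2o1 | target

## Totals
Total steps: 10 (convergent). Longest linear sequence: 7 steps (7 → 9 → 11 → 12 → 14 → 15 → 16 → 17).

## Three steps most likely to fail
1. **Step 3 (proposed new Ir C–H borylation).** Risks are mixtures from C3 or A‑ring borylation, di‑borylation at C3′/C5′, and O‑borylation.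
   Fallback (known chemistry): use 3‑iodo‑4‑methoxybenzaldehyde in Step 1, then I2/DMSO, to make the 3′‑iodoflavone. Convert it to the Bpin by Miyaura borylation (B2pin2, Pd(dppf)Cl2, KOAc) to give 6.
2. **Step 9 (hindered Suzuki coupling).** Risks are protodeboronation of the ortho‑OMe arylboronate and a sluggish di‑ortho‑substituted coupling.
   Fallback: reverse the polarity. Convert 15 to its 6‑Bpin by Miyaura borylation and couple it with the 3′‑iodoflavone from fallback 1, using Pd/SPhos or a Pd‑PEPPSI catalyst.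
3. **Step 7 (AFO).** Risks are aurone formation and low flavonol yield on the electron‑rich, iodo‑substituted chalcone.
   Fallback: cyclise chalcone 12 to the flavanone (NaOAc, EtOH, reflux). Then hydroxylate at C3 (KHMDS, Davis oxaziridine) and dehydrogenate to the flavonol (I2/NaOAc or DDQ).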